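**Plan**

- Retrosynthetic cuts: (a) the C(sp)–C(sp2) bond of the enyne (Sonogashira); (b) both ring C–O bonds to the peroxide, i.e. the O–O unit is excised from the 1,2-dioxane to leave a cyclobutanol; (c) one cyclobutane C–C bond (ketyl–enoate coupling); (d) the enoate C=C (cross-metathesis); (e) a ketone C–C bond (acylation).
- Forward order: acyclic keto-enoate → cyclobutanol (four-membered ring) → 1,2-dioxan-3-ol (six-membered, O2 inserted) → methoxy peroxyketal → resolution → attachment of the C11 dienyl unit last.
- Enabling feature: the strained tertiary cyclobutanol, whose ring bond C(OH)–CH(CH2CO2Me) breaks homolytically. This leaves a ketone at the carbinol carbon (future C6) and a secondary radical at the arm-bearing carbon (future C3), held apart by the two ring CH2 groups (future C5, C4), so that O2 bridges them into the 1,2-dioxane.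
- Stereochemistry: the cyclobutanol configuration is immaterial, because the radical step erases it and all isomers converge. C6 is set relative to C3 by thermodynamic (anomeric) ketalisation. The absolute configuration comes from an enzymatic kinetic resolution of the methyl ester, because the radical step necessarily gives racemic C3. The E-alkene comes from a Takai olefination and is retained in the coupling.

Key step: step 5

Assumption: the sense of enantiomer preference of a hydrolase towards this β-peroxy ester cannot be predicted; the route is written for an enzyme, found by screening, that hydrolyses the (3S,6R)-ester faster.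

**Route**

Step 1
Reactants: 1 (5-chloropent-1-yn-1-yl)trimethylsilane; 2 pent-4-enoyl chloride
Product: 4 10-(trimethylsilyl)dec-1-en-9-yn-5-one, via [5-(trimethylsilyl)pent-4-yn-1-yl]magnesium chloride 3 (not isolated)
Conditions: Mg, THF, reflux; then 2, Fe(acac)3 (3 mol%), THF, −78 °C
Reagents that add atoms: none
Why: Iron-catalysed acylation of a primary alkyl Grignard reagent with an acid chloride is fast at −78 °C and should stop at the ketone, with the silyl-capped alkyne and the terminal alkene as spectators.

Step 2
Reactants: 4 10-(trimethylsilyl)dec-1-en-9-yn-5-one; 5 methyl acrylate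
Product: 6 methyl (E)-6-oxo-11-(trimethylsilyl)undec-2-en-10-ynoate
Conditions: Hoveyda–Grubbs II (3 mol%), methyl acrylate (4 equiv), CH2Cl2, 40 °C
Reagents that add atoms: none
Why: Olefin cross-metathesis of an unhindered terminal alkene with an acrylate should give the E-enoate selectively, and the silyl cap keeps the alkyne out of enyne metathesis.

Step 3
Reactants: 6 methyl (E)-6-oxo-11-(trimethylsilyl)undec-2-en-10-ynoate
Product: 7 methyl 2-[(1R*,2S*)-2-hydroxy-2-[5-(trimethylsilyl)pent-4-yn-1-yl]cyclobutyl]acetate
Conditions: SmI2 (2.5 equiv), THF/MeOH (4:1), 0 °C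
Reagents that add atoms: none
Why: SmI2-mediated ketyl–olefin 4-exo-trig cyclisation: the samarium ketyl adds to the β-carbon of the enoate and the enolate is protonated by MeOH; the anti arrangement expected for this reaction type (OH trans to the CH2CO2Me arm) prevents lactonisation, and both new stereocentres are erased again in step 5.

Step 4
Reactants: 7 methyl 2-[(1R*,2S*)-2-hydroxy-2-[5-(trimethylsilyl)pent-4-yn-1-yl]cyclobutyl]acetate
Product: 8 methyl 2-[(1R*,2S*)-2-hydroxy-2-(pent-4-yn-1-yl)cyclobutyl]acetate
Conditions: K2CO3 (0.2 equiv), MeOH, rt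
Reagents that add atoms: none
Why: Methoxide-mediated protodesilylation of the alkynylsilane frees the terminal alkyne before any peroxide is present; transesterification of the methyl ester in MeOH is degenerate and the trans hydroxy ester cannot lactonise.

Step 5
Reactants: 8 methyl 2-[(1R*,2S*)-2-hydroxy-2-(pent-4-yn-1-yl)cyclobutyl]acetate
Product: 10 methyl 2-[6-hydroxy-6-(pent-4-yn-1-yl)-1,2-dioxan-3-yl]acetate, via methyl 3-hydroperoxy-6-oxoundec-10-ynoate 9 (not isolated)
Conditions: Co(acac)2 (20 mol%), O2 (1 atm), 1,2-dichloroethane, 40 °C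
Reagents that add atoms: dioxygen, O=O
Why: Co(acac)2/O2 turns the tertiary cyclobutanol into its alkoxy radical, whose strain-driven β-scission breaks the C(OH)–CH(CH2CO2Me) ring bond to leave the ketone at the former carbinol carbon and a secondary alkyl radical at the arm-bearing carbon; triplet O2 captures this radical, the peroxyl radical is reduced to hydroperoxide 9 by the cobalt/cyclobutanol redox chain, and 9 closes on the γ-ketone. The closest known reaction type is the cobalt-catalysed aerobic oxidative ring expansion of 2-substituted cyclobutanols to 1,2-dioxan-3-ols. The 1,2-dioxane closes by reversible 6-exo-trig addition of the hydroperoxide oxygen to the ketone (hemiketalisation), so the four-membered carbocycle grows by the two oxygen atoms inserted between the two former ring neighbours. The CH–OO centre (C3) arises from a planar radical and is therefore racemic whatever the configuration of 8 (all cyclobutanol isomers converge), the hemiketal centre stays mobile until step 6, and the absolute configuration is settled in step 7. The step needs scission of the ring bond towards the substituted carbon and not towards the ring CH2 or the side chain, which the secondary versus primary radical stability and the relief of ring strain should secure, and it needs O2 capture to outrun radical attack on the terminal alkyne, which the near diffusion-controlled oxygenation of alkyl radicals should secure; the ester arm trans to the hydroxyl cannot lactonise, so the alcohol stays free.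

Step 6
Reactants: 10 methyl 2-[6-hydroxy-6-(pent-4-yn-1-yl)-1,2-dioxan-3-yl]acetate
Product: 11 methyl 2-[(3S*,6R*)-6-methoxy-6-(pent-4-yn-1-yl)-1,2-dioxan-3-yl]acetate
Conditions: p-TsOH·H2O (5 mol%), MeOH, 0 °C to rt
Reagents that add atoms: methanol, CO
Why: Acid-catalysed exchange of the peroxy-hemiketal OH for OMe is reversible and should settle on the isomer with OMe axial (anomeric effect) and both carbon substituents equatorial, which is the required isomer with OMe cis to the CH2CO2Me arm; the secondary C3–O bond does not ionise, so C3 is untouched.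

Step 7
Reactants: 11 methyl 2-[(3S*,6R*)-6-methoxy-6-(pent-4-yn-1-yl)-1,2-dioxan-3-yl]acetate
Product: 12 2-[(3S,6R)-6-methoxy-6-(pent-4-yn-1-yl)-1,2-dioxan-3-yl]acetic acid
Conditions: hydrolase chosen by screening (e.g. immobilised Candida antarctica lipase B), phosphate buffer pH 7.0/MTBE, 25 °C, stopped near 40% conversion; NaHCO3 extraction
Reagents that add atoms: water, O
Why: Enzymatic kinetic resolution by enantioselective ester hydrolysis: the C3 stereocentre lies β to the acyl carbon inside the acyl-binding site, so one enantiomer should be hydrolysed faster and is collected as the acid, while the unreacted (3R,6S)-ester stays in the organic phase; the neutral pH spares the base-sensitive β-peroxy ester.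

Step 8
Reactants: 13 dec-9-en-1-ol
Product: 14 dec-9-enal
Conditions: TEMPO (10 mol%), PhI(OAc)2 (1.1 equiv), CH2Cl2, rt
Reagents that add atoms: none
Why: Oxoammonium-mediated oxidation of a primary alcohol should stop at the aldehyde under anhydrous conditions and leave the terminal alkene untouched.

Step 9
Reactants: 14 dec-9-enal
Product: 15 (E)-1-iodoundeca-1,10-diene
Conditions: CrCl2 (6 equiv), CHI3 (2 equiv), 1,4-dioxane/THF (6:1), 0 °C to rt
Reagents that add atoms: iodoform, IC(I)I
Why: Takai olefination: the geminal dichromium reagent adds to the aldehyde and the anti-periplanar elimination should give the E-vinyl iodide preferentially (dioxane as co-solvent favours E), with the remote alkene inert.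

Step 10
Reactants: 12 2-[(3S,6R)-6-methoxy-6-(pent-4-yn-1-yl)-1,2-dioxan-3-yl]acetic acid; 15 (E)-1-iodoundeca-1,10-diene
Product: 16 2-[(3S,6R)-6-[(6E)-hexadeca-6,15-dien-4-yn-1-yl]-6-methoxy-1,2-dioxan-3-yl]acetic acid
Conditions: Pd(PPh3)4 (5 mol%), CuI (10 mol%), i-Pr2NH (3 equiv), degassed THF, rt, dark
Reagents that add atoms: none
Why: Sonogashira coupling joins the terminal alkyne to the vinyl iodide with retention of the E geometry; the dialkyl peroxyketal is expected to tolerate Pd(0)/Cu(I) at room temperature, and the carboxylate formed with the amine cannot undergo the β-elimination open to a β-peroxy ester, so both stereocentres should persist.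

**Compound list**

1 | (5-chloropent-1-yn-1-yl)trimethylsilane | C[Si](C)(C)C#CCCCCl | starting material
2 | pent-4-enoyl chloride | C=CCCC(=O)Cl | starting material
3 | [5-(trimethylsilyl)pent-4-yn-1-yl]magnesium chloride | C[Si](C)(C)C#CCCC[Mg]Cl | intermediate
4 | 10-(trimethylsilyl)dec-1-en-9-yn-5-one | C=CCCC(=O)CCCC#C[Si](C)(C)C | intermediate
5 | methyl acrylate | C=CC(=O)OC | starting material
6 | methyl (E)-6-oxo-11-(trimethylsilyl)undec-2-en-10-ynoate | COC(=O)/C=C/CCC(=O)CCCC#C[Si](C)(C)C | intermediate
7 | methyl 2-[(1R*,2S*)-2-hydroxy-2-[5-(trimethylsilyl)pent-4-yn-1-yl]cyclobutyl]acetate (racemate, OH trans to the CH2CO2Me arm; one enantiomer drawn) | C[Si](C)(C)C#CCCC[C@]1(O)CC[C@@H]1CC(=O)OC | intermediate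
8 | methyl 2-[(1R*,2S*)-2-hydroxy-2-(pent-4-yn-1-yl)cyclobutyl]acetate (racemate; one enantiomer drawn) | C#CCCC[C@]1(O)CC[C@@H]1CC(=O)OC | intermediate
9 | methyl 3-hydroperoxy-6-oxoundec-10-ynoate (racemic) | C#CCCCC(=O)CCC(OO)CC(=O)OC | intermediate
10 | methyl 2-[6-hydroxy-6-(pent-4-yn-1-yl)-1,2-dioxan-3-yl]acetate (hemiketal epimers, racemic at C3) | C#CCCCC1(O)CCC(CC(=O)OC)OO1 | intermediate
11 | methyl 2-[(3S*,6R*)-6-methoxy-6-(pent-4-yn-1-yl)-1,2-dioxan-3-yl]acetate (racemate, OMe cis to the CH2CO2Me arm; one enantiomer drawn) | C#CCCC[C@]1(OC)CC[C@@H](CC(=O)OC)OO1 | intermediate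
12 | 2-[(3S,6R)-6-methoxy-6-(pent-4-yn-1-yl)-1,2-dioxan-3-yl]acetic acid | C#CCCC[C@]1(OC)CC[C@@H](CC(=O)O)OO1 | intermediate
13 | dec-9-en-1-ol | C=CCCCCCCCCO | starting material
14 | dec-9-enal | C=CCCCCCCCC=O | intermediate
15 | (E)-1-iodoundeca-1,10-diene | C=CCCCCCCC/C=C/I | intermediate
16 | 2-[(3S,6R)-6-[(6E)-hexadeca-6,15-dien-4-yn-1-yl]-6-methoxy-1,2-dioxan-3-yl]acetic acid | C=CCCCCCCC/C=C/C#CCCC[C@]1(OC)CC[C@@H](CC(=O)O)OO1 | target

**Step count**

Total steps: 10. Longest linear sequence: 8 (steps 1–7 and 10); the vinyl iodide (steps 8–9) is made in parallel.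

**Steps most likely to fail, with fallbacks**

Step 5. The alkoxy radical may form too slowly from the hindered tertiary alcohol, the scission may be unselective, or peroxyl-radical chain oxidation may attack the propargylic and α-keto C–H positions.

The fallback brings the peroxide in by polar chemistry and closes the ring by C–O bond formation; it sets out from 6 and returns at 11.
- 6 is desilylated (K2CO3, MeOH) to methyl (E)-6-oxoundec-2-en-10-ynoate F1.
- F1 is ketalised (HC(OMe)3, MeOH, cat. TsOH) to methyl (E)-6,6-dimethoxyundec-2-en-10-ynoate F2.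
- One methoxy group is exchanged for a hydroperoxy group (urea–H2O2, cat. Sc(OTf)3, MeOH) to give methyl (E)-6-hydroperoxy-6-methoxyundec-2-en-10-ynoate F3.
- F3 is closed by base-mediated 6-exo-trig intramolecular oxa-Michael addition (Et2NH, CF3CH2OH, rt). This should give racemic 11 together with its ketal epimer methyl 2-[(3R*,6R*)-6-methoxy-6-(pent-4-yn-1-yl)-1,2-dioxan-3-yl]acetate F4.
- F4 is converged on 11 by the TsOH/MeOH equilibration of step 6.

Step 7. The hydrolase may discriminate the enantiomers poorly (stereocentre two bonds from the reacting carbonyl), or only enzymes of the opposite preference may be found.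

The fallback replaces the kinetic resolution by separation of covalent diastereomers; it sets out from 11 and returns at 12.
- 11 is hydrolysed without selectivity (LiOH, THF/H2O, 0 °C) to the racemic acid 2-[(3S*,6R*)-6-methoxy-6-(pent-4-yn-1-yl)-1,2-dioxan-3-yl]acetic acid F5.
- N-Acylation of (S)-4-benzyloxazolidin-2-one with F5 (DCC, cat. DMAP, CH2Cl2) gives two imides, separated by chromatography: (4S)-4-benzyl-3-{2-[(3S,6R)-6-methoxy-6-(pent-4-yn-1-yl)-1,2-dioxan-3-yl]acetyl}-1,3-oxazolidin-2-one F6 and its (3R,6S) diastereomer (4S)-4-benzyl-3-{2-[(3R,6S)-6-methoxy-6-(pent-4-yn-1-yl)-1,2-dioxan-3-yl]acetyl}-1,3-oxazolidin-2-one F7.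
- F6 is cleaved with LiOH/H2O2 (THF/H2O, 0 °C) to 12.

Step 3. Simple reduction of the ketone or pinacol coupling may outrun the slow four-membered ring closure on a tether without substituents, and any cis product may be lost by lactonisation.

The fallback makes the four-membered ring first by cycloaddition and then adds the side chain; it sets out from Grignard reagent 3 (made from 1 as in step 1) and returns at 10.
- Commercial methyl 4-(dimethylamino)-4-oxobutanoate is activated (Tf2O, 2,4,6-collidine, 1,2-dichloroethane) and undergoes keteniminium–ethene [2+2] cycloaddition to N-[2-(2-methoxy-2-oxoethyl)cyclobutylidene]-N-methylmethanaminium triflate F8.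
- Aqueous NaHCO3 hydrolysis of F8 gives methyl 2-(2-oxocyclobutyl)acetate F9.
- Reagent 3 with CeCl3 (THF, −78 °C, cold NH4Cl quench) adds to the ketone of F9 in preference to the ester, anti to the arm. This should give the syn cyclobutanol methyl 2-[(1R*,2R*)-2-hydroxy-2-[5-(trimethylsilyl)pent-4-yn-1-yl]cyclobutyl]acetate F10, which is kept away from acid and base because its hydroxyl is cis to the ester arm.
- Buffered desilylation (TBAF/AcOH, THF, 0 °C) gives methyl 2-[(1R*,2R*)-2-hydroxy-2-(pent-4-yn-1-yl)cyclobutyl]acetate F11, the carbinol epimer of 8.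
- F11 is submitted to step 5 and should give the same 10, since the cyclobutane configuration is erased there.

Further compounds
F1 | step 5 | methyl (E)-6-oxoundec-2-en-10-ynoate | COC(=O)/C=C/CCC(=O)CCCC#C
F2 | step 5 | methyl (E)-6,6-dimethoxyundec-2-en-10-ynoate | COC(=O)/C=C/CCC(OC)(OC)CCCC#C
F3 | step 5 | methyl (E)-6-hydroperoxy-6-methoxyundec-2-en-10-ynoate (racemic) | COC(=O)/C=C/CCC(OC)(OO)CCCC#C
F4 | step 5 | methyl 2-[(3R*,6R*)-6-methoxy-6-(pent-4-yn-1-yl)-1,2-dioxan-3-yl]acetate (racemate; one enantiomer drawn) | C#CCCC[C@@]1(OC)CC[C@@H](CC(=O)OC)OO1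
F5 | step 7 | 2-[(3S*,6R*)-6-methoxy-6-(pent-4-yn-1-yl)-1,2-dioxan-3-yl]acetic acid (racemate; one enantiomer drawn) | C#CCCC[C@]1(OC)CC[C@@H](CC(=O)O)OO1
F6 | step 7 | (4S)-4-benzyl-3-{2-[(3S,6R)-6-methoxy-6-(pent-4-yn-1-yl)-1,2-dioxan-3-yl]acetyl}-1,3-oxazolidin-2-one | C#CCCC[C@]1(OC)CC[C@@H](CC(=O)N2[C@@H](Cc3ccccc3)COC2=O)OO1
F7 | step 7 | (4S)-4-benzyl-3-{2-[(3R,6S)-6-methoxy-6-(pent-4-yn-1-yl)-1,2-dioxan-3-yl]acetyl}-1,3-oxazolidin-2-one | C#CCCC[C@@]1(OC)CC[C@H](CC(=O)N2[C@@H](Cc3ccccc3)COC2=O)OO1
F8 | step 3 | N-[2-(2-methoxy-2-oxoethyl)cyclobutylidene]-N-methylmethanaminium triflate (racemic) | COC(=O)CC1CCC1=[N+](C)C.[O-]S(=O)(=O)C(F)(F)F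
F9 | step 3 | methyl 2-(2-oxocyclobutyl)acetate (racemic) | COC(=O)CC1CCC1=O
F10 | step 3 | methyl 2-[(1R*,2R*)-2-hydroxy-2-[5-(trimethylsilyl)pent-4-yn-1-yl]cyclobutyl]acetate (racemate, OH cis to the arm; one enantiomer drawn) | C[Si](C)(C)C#CCCC[C@@]1(O)CC[C@@H]1CC(=O)OC
F11 | step 3 | methyl 2-[(1R*,2R*)-2-hydroxy-2-(pent-4-yn-1-yl)cyclobutyl]acetate (racemate; one enantiomer drawn) | C#CCCC[C@@]1(O)CC[C@@H]1CC(=O)OC
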